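## Structural features

The target (C30H22O8) is a 3,3''-biflavanone: two 7-hydroxy-2-(4-hydroxyphenyl)chroman-4-one units (rings A and C, with ring B on C2) held together only by the C3–C3'' single bond. The chain C2–C3–C3''–C2'' therefore carries four contiguous stereocentres, and the structure decodes as (2S,3R,3''S,2''R). Each ring C is 2,3-trans, with ring B and the other half both equatorial, and the two halves are mirror images, so the compound is the achiral meso diastereomer. All four centres are labile: C3 and C3'' are α to the C4 ketones and enolise, while C2 and C2'' are erased by retro-oxa-Michael opening of ring C in base or by benzylic ionisation assisted by the 4'-oxygen in acid. The four phenols add sensitivity to oxidants and strong Lewis acids. The trans relation inside each ring is therefore free under equilibrating conditions, whereas the relation between the halves (meso against the C2-symmetric racemate) is hardly biased; this, together with the crowded bond system around C3–C3'', is the real difficulty. The key step uses the fact that C2–C3–C3''–C2'', with ring B on each terminal carbon and the aroyl carbons C4 and C4'' on the inner ones, is a 1,4-diarylbuta-1,3-diyne to which two salicylaldehyde formyl C–H bonds have been added. The ortho-hydroxyl of that aldehyde directs the C–H activation and later becomes O1 and O1'' of the rings C.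

## Logic of the disconnections

9 ⇒ 8. The four phenolic O–H bonds are traced back to O–CH2Ph bonds. The phenols must be masked through rhodium catalysis and basic ring closure, and benzyl is chosen because it is removed without acid or base. Nothing is gained in skeleton, but 8 is non-polar and crystalline enough to be separated from its diastereomer. The forward step must cleave four benzyl ethers while sparing the benzylic C2–O1 bonds, the C4 ketones and the stereocentres.

8 ⇒ 5 (through 6 and 7). The bonds O1–C2 and O1''–C2'' are cut in the retro-oxa-Michael sense. This removes both rings C and all four stereocentres at once and leaves an acyclic, achiral precursor with only two alkene geometries. The forward step must close two rings on α-branched enones, settle each ring as 2,3-trans under thermodynamic control, and draw the unwanted diastereomer 7 over to 8 by removal of 8 and re-equilibration through 6.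

5 ⇒ 2 + two molecules of 3 (through 4). The bonds C3–C4 and C3''–C4'' are cut together with the C–H bonds at C2 and C2'', a retro-hydroacylation. Each half of 5 is an aldehyde C–H bond added across an alkyne, and the hydroxyl needed later for ring closure is the group that enables chelation-assisted C–H activation. A C58 skeleton falls into one C30 and two C14 pieces with no by-product. The forward step must place both acyl groups on the inner alkyne carbons by syn addition and must tolerate a conjugated diyne.

2 ⇒ two molecules of 1. The central sp–sp bond (the future C3–C3'') is cut. The diyne is symmetric, so oxidative homocoupling of one terminal alkyne suffices, and a single commercial building block remains. The forward step makes no special demand.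

## Other disconnections considered

Alternative 1: The cut is at C2–C3 and C2''–C3'' (aldol) and at O1–C2 and O1''–C2'' (oxa-Michael); the C3–C3'' bond is already present in the succinyl bridge of diketone A1. In the forward step an amine-mediated Kabbe condensation of A1 with two equivalents of aldehyde A2 would give A3, which is identical with 8.
- In favour: only classical carbonyl chemistry is used, no precious metal is needed, and rings C close in the same operation that builds the carbon skeleton.
- Against: A1 is not commercial in this protected form and needs about two steps. The two condensations must occur at adjacent methylenes, the second next to a newly formed, reversible flavanone. A 1,4-diketone can also cyclodehydrate to a 2,5-diarylfuran.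
- Comparison: on structure the two plans are equal, since both leave all four stereocentres to thermodynamic control and need the same separation. On mechanism the alternative is the better, because every event has close precedent whereas the chosen key step is an extrapolation. On step economy the two are about equal (roughly four steps each). The chosen plan offers complete atom economy in the assembly, three commercial pieces, and a defined (E,E) precursor without water-releasing equilibria.

Alternative 2: The cut is at C4–C4a and O1–C8a (ring A arrives as an aryne) and at O1–C2. In the forward step, fluoride-triggered aryne generation from silyl triflate A5 in the presence of diacid A4 would insert the aryne into each carboxyl C–O bond and close both rings by oxa-Michael addition, giving A6.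
- In favour: A4 is the product of a classical twofold Stobbe condensation and saponification. Aryne insertion into β-substituted acrylic acids with ring closure to chroman-4-ones is an established reaction type. The key step closes both rings C, which the chosen key step does not; on this point the alternative is the better.
- Against: regiocontrol depends on a chlorine that is absent from the target and must be removed afterwards. A5 needs a multistep preparation. A diacid can protonate the aryl anion (giving simple aryl esters) or close to the anhydride, and two insertions must both succeed. The methyl ethers require a Lewis-acid demethylation on the epimerisable biflavanone.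
- Comparison: on structure the plans are equal in stereocontrol (thermodynamic in both). On mechanism the alternative has precedent on simple substrates, but the twofold case on a diacid is as untested as the chosen twofold hydroacylation. On step economy the chosen plan is clearly shorter, about four steps against nine or more, and carries no sacrificial substituent.

Alternative 3: The cut is at C2–C3 and C2''–C3'' by a [4+2] cycloaddition in which the inner diene carbons are sacrificial. In the forward step, heating diene A7 with cis-enedione A8 would give the all-cis cyclohexene A9 through the endo transition state.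
- In favour: the cycloaddition is suprafacial and stereospecific. The all-cis array of A9 maps onto 2,3-trans, 2'',3''-trans and meso once the ring-alkene carbons are exchanged for oxygen with retention. It is the only plan here that fixes the relation between the two halves by design, and on stereocontrol it is the better of the two.
- Against: A8 isomerises readily to the trans isomer under heat or light, which would deliver the wrong C3/C3'' relation, and 1,4-diaryl dienes are sluggish. After the cycloaddition the ring alkene must be cleaved, both carbon termini exchanged for oxygen in the presence of two electron-rich aryl ketones and epimerisable α-centres, the rings closed by fluoride displacement, and four methyl ethers removed. The final Lewis-acid step can erode the stereochemistry so laboriously set.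
- Comparison: on structure the alternative is better in principle. On mechanism its key step is secure, but the steps after it are harder than the two that follow the chosen key step. On step economy (nine or more steps, two carbons and two fluorines discarded) it is clearly worse.

Key step: step 2

Remark: benzyl ethers are preferred to methyl ethers as phenol protection so that the last step is a neutral hydrogenolysis and not a Lewis-acid demethylation of an epimerisable biflavanone. The skeletons of the diyne and of the bis-chalcone are unaffected by this choice. Both benzyl-protected building blocks, 1 and 3, are assumed to be commercially available. The (E,E) geometry of 5 follows from syn addition, and the meso (2S,3R,2''R,3''S) configuration of 9 corresponds to two 2,3-trans rings of opposite handedness.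

## Steps

Step 1
Reactants: 1 1-(benzyloxy)-4-ethynylbenzene (2 equiv)
Product: 2 1,4-bis[4-(benzyloxy)phenyl]buta-1,3-diyne
Conditions: CuCl (10 mol%), TMEDA (20 mol%), O2 (1 atm), acetone, 25 °C
Reagents that add atoms: none
Why: Glaser–Hay oxidative homocoupling: two molecules of 1 are converted by CuCl/TMEDA into alkynylcopper species, which O2 oxidises so that the two alkynyl groups are joined at their sp carbons. The benzyl ether is inert and water is the only by-product.

Step 2
Reactants: 2 1,4-bis[4-(benzyloxy)phenyl]buta-1,3-diyne; 3 4-(benzyloxy)-2-hydroxybenzaldehyde (2.4 equiv)
Product: 5 (2E,3E)-1,4-bis[4-(benzyloxy)-2-hydroxyphenyl]-2,3-bis[4-(benzyloxy)benzylidene]butane-1,4-dione, via enynone mono-adduct 4 (not isolated)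
Conditions: [RhCl(cod)]2 (2.5 mol%), 1,1'-bis(diphenylphosphino)ferrocene (5.5 mol%), Na2CO3 (10 mol%), toluene, 110 °C, argon
Reagents that add atoms: none
Why: Proposed new method: twofold hydroacylation of a conjugated 1,3-diyne by a salicylaldehyde is not established, and the closest known reaction type is the hydroacylation of isolated internal alkynes by salicylaldehydes with [RhCl(cod)]2, a diphosphine and a weak base, which gives 2-alkenoylphenols by syn addition. Na2CO3 turns 3 into a rhodium phenoxide, and the chelated formyl C–H bond adds oxidatively to monovalent rhodium to give a five-membered acyl(hydrido) chelate of trivalent rhodium that resists loss of CO. Coordination of one alkyne of 2 and syn hydrometalation should deliver hydride to the aryl-bearing carbon (C2) and rhodium to the inner carbon (C3), where the neighbouring alkyne stabilises the alkenyl–metal bond in a propargyl-like manner, as is usual for hydrometalations of 1,3-diynes. C–C reductive elimination then forms C3–C4 and releases 4, whose remaining alkyne is flanked by an alkenyl group offering comparable allyl-type stabilisation and should repeat the cycle to form C3''–C4''. No ring is closed and no stereocentre is created; the only stereochemical element is the alkene geometry, and syn addition places each aroyl group trans to ring B, which is the (E,E) isomer. The selectivities required are acylation of the inner carbon at both alkynes and hydroacylation in preference to decarbonylation, diyne oligomerisation and phenol addition to the remaining alkyne; the first rests on the electronic bias of the diyne, the others on the phenoxide chelate and the wide-bite-angle diphosphine. Partial oxa-Michael closure of 4 or 5 under these conditions would be harmless, because such material converges on the products of step 3.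

Step 3
Reactants: 5 (2E,3E)-1,4-bis[4-(benzyloxy)-2-hydroxyphenyl]-2,3-bis[4-(benzyloxy)benzylidene]butane-1,4-dione
Product: 8 meso-(2S,3R,2''R,3''S)-7,7''-bis(benzyloxy)-2,2''-bis[4-(benzyloxy)phenyl]-3,3''-bichromane-4,4''-dione, via mono-cyclised flavanone 6 (not isolated), via C2-symmetric diastereomer 7 (not isolated)
Conditions: NaOAc (6 equiv), EtOH–THF (2:1), 75 °C; 8 removed by crystallisation, mother liquor returned to the same conditions
Reagents that add atoms: none
Why: Two successive 6-endo-trig oxa-Michael additions (the chalcone–flavanone isomerisation) of the ring-A phenoxides to C2 and C2'' close both rings C, and reversible ring opening together with C3 enolisation should leave each ring 2,3-trans with both substituents equatorial. The relation between the two halves is not biased, so the second closure of 6 should give 8 together with 7, and the two interconvert under the same conditions by retro-oxa-Michael opening to 6 and reclosure. Crystallisation removes 8, and the remainder, rich in 7, is returned to the conditions without isolation until it has been drawn over to 8.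

Step 4
Reactants: 8 meso-(2S,3R,2''R,3''S)-7,7''-bis(benzyloxy)-2,2''-bis[4-(benzyloxy)phenyl]-3,3''-bichromane-4,4''-dione
Product: 9 meso-(2S,3R,2''R,3''S)-7,7''-dihydroxy-2,2''-bis(4-hydroxyphenyl)-3,3''-bichromane-4,4''-dione (CNP0231820.1)
Conditions: H2 (1 atm), 10% Pd/C, THF–MeOH (1:1), 25 °C
Reagents that add atoms: none
Why: Catalytic hydrogenolysis cleaves the four aryl benzyl ethers under neutral conditions, so neither retro-oxa-Michael opening nor C3 enolisation can disturb the stereocentres fixed in 8. Aryl benzyl ethers are cleaved faster than the ring benzylic C2–O1 bond is broken or the aryl ketone reduced, so the reaction is stopped once four equivalents of H2 are taken up.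

## Compound list

1 | 1-(benzyloxy)-4-ethynylbenzene | C#Cc1ccc(OCc2ccccc2)cc1 | starting material
2 | 1,4-bis[4-(benzyloxy)phenyl]buta-1,3-diyne | C(#CC#Cc1ccc(OCc2ccccc2)cc1)c1ccc(OCc2ccccc2)cc1 | intermediate
3 | 4-(benzyloxy)-2-hydroxybenzaldehyde | O=Cc1ccc(OCc2ccccc2)cc1O | starting material
4 | (E)-1-[4-(benzyloxy)-2-hydroxyphenyl]-2-[4-(benzyloxy)benzylidene]-4-[4-(benzyloxy)phenyl]but-3-yn-1-one | O=C(c1ccc(OCc2ccccc2)cc1O)/C(C#Cc1ccc(OCc2ccccc2)cc1)=C/c1ccc(OCc2ccccc2)cc1 | intermediate (not isolated)
5 | (2E,3E)-1,4-bis[4-(benzyloxy)-2-hydroxyphenyl]-2,3-bis[4-(benzyloxy)benzylidene]butane-1,4-dione | c1ccccc1COc1ccc(/C=C(/C(=O)c2ccc(OCc3ccccc3)cc2O)C(=C/c2ccc(OCc3ccccc3)cc2)\C(=O)c2ccc(OCc3ccccc3)cc2O)cc1 | intermediate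
6 | rac-(2S,3R)-7-(benzyloxy)-2-[4-(benzyloxy)phenyl]-3-{(E)-1-[4-(benzyloxy)-2-hydroxybenzoyl]-2-[4-(benzyloxy)phenyl]ethenyl}chroman-4-one (2,3-trans; one enantiomer drawn) | O=C1c2ccc(OCc3ccccc3)cc2O[C@H](c2ccc(OCc3ccccc3)cc2)[C@H]1C(=C/c1ccc(OCc2ccccc2)cc1)\C(=O)c1ccc(OCc2ccccc2)cc1O | intermediate (not isolated)
7 | rac-(2S,3R,2''S,3''R)-7,7''-bis(benzyloxy)-2,2''-bis[4-(benzyloxy)phenyl]-3,3''-bichromane-4,4''-dione (C2-symmetric, both rings 2,3-trans; one enantiomer drawn) | O=C1c2ccc(OCc3ccccc3)cc2O[C@H](c2ccc(OCc3ccccc3)cc2)[C@H]1[C@H]1C(=O)c2ccc(OCc3ccccc3)cc2O[C@@H]1c1ccc(OCc2ccccc2)cc1 | intermediate (not isolated)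
8 | meso-(2S,3R,2''R,3''S)-7,7''-bis(benzyloxy)-2,2''-bis[4-(benzyloxy)phenyl]-3,3''-bichromane-4,4''-dione | O=C1c2ccc(OCc3ccccc3)cc2O[C@H](c2ccc(OCc3ccccc3)cc2)[C@H]1[C@@H]1C(=O)c2ccc(OCc3ccccc3)cc2O[C@H]1c1ccc(OCc2ccccc2)cc1 | intermediate
9 | meso-(2S,3R,2''R,3''S)-7,7''-dihydroxy-2,2''-bis(4-hydroxyphenyl)-3,3''-bichromane-4,4''-dione | O=C1c2ccc(O)cc2O[C@H](c2ccc(O)cc2)[C@H]1[C@@H]1C(=O)c2ccc(O)cc2O[C@H]1c1ccc(O)cc1 | target

## Step count and risks

Total step count: 4. Longest linear sequence: 4 steps (1 → 2 → 5 → 8 → 9).

**Step 2 (key step, beyond known chemistry).**
Most likely failure: loss of regiocontrol or arrest after the first addition. Rhodium may be placed on the aryl-bearing carbon at one alkyne, or the hindered, electron-poor enyne 4 may not insert a second time, while rhodium-mediated oligomerisation consumes 2.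
Fallback (known chemistry): it sets out from 1 and 3 and comes back at 8, making the central bond last instead of first. Hydroacylation of the single terminal alkyne of 1 by 3 with the same rhodium system, a reaction type known for simple alkynes, should give the 2'-hydroxychalcone (E)-1-[4-(benzyloxy)-2-hydroxyphenyl]-3-[4-(benzyloxy)phenyl]prop-2-en-1-one F1. The acyl group is expected on the unsubstituted alkyne carbon, and any branched regioisomer would be removed by chromatography at this stage. NaOAc in hot ethanol closes F1 to racemic 7-(benzyloxy)-2-[4-(benzyloxy)phenyl]chroman-4-one F2. Soft enolisation with Me3SiOTf and Et3N gives the silyl enol ether {7-(benzyloxy)-2-[4-(benzyloxy)phenyl]-2H-chromen-4-yl}oxy(trimethyl)silane F3. Oxidative homocoupling of F3 with Ag2O in DMSO joins C3 to C3'' and should give a mixture of 7 and 8, which is equilibrated with NaOAc and worked up as in step 3 to deliver 8.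

**Step 3.**
Most likely failure: incomplete closure of the second ring on the twisted α-branched enone, double-bond migration by γ-protonation of the cross-conjugated dienolate formed after the first closure, or failure of the meso isomer to crystallise selectively, so that the equilibrium cannot be drained at the benzyl ether stage.
Fallback: it sets out from 5 and comes back at 9, reversing the order of deprotection and ring closure. The benzyl ethers of 5 are cleaved with BCl3 and pentamethylbenzene in CH2Cl2 at −78 °C, which leaves the alkenes untouched, to give (2E,3E)-1,4-bis(2,4-dihydroxyphenyl)-2,3-bis(4-hydroxybenzylidene)butane-1,4-dione F4. F4 is cyclised and equilibrated in aqueous methanolic NaOAc, and the meso polyphenol 9 is separated by reversed-phase chromatography from its C2-symmetric diastereomer, rac-(2S,3R,2''S,3''R)-7,7''-dihydroxy-2,2''-bis(4-hydroxyphenyl)-3,3''-bichromane-4,4''-dione F5, which is returned to the equilibration.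

**Step 4.**
Most likely failure: over-reduction, meaning hydrogenolytic opening of the benzylic C2–O1 bonds or reduction of the C4 ketones, or stalling through poor solubility of partly debenzylated material.
Fallback: it sets out from 8 and comes back at 9 and makes no new compound. The reductive cleavage is replaced by Lewis-acid dealkylation with BCl3 and pentamethylbenzene in CH2Cl2 at −78 °C, in which the benzyl cations are trapped by the arene and no hydride source is present. The low temperature limits ionisation at C2.

## Further compounds

F1 | step 2 | (E)-1-[4-(benzyloxy)-2-hydroxyphenyl]-3-[4-(benzyloxy)phenyl]prop-2-en-1-one | O=C(/C=C/c1ccc(OCc2ccccc2)cc1)c1ccc(OCc2ccccc2)cc1O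
F2 | step 2 | rac-7-(benzyloxy)-2-[4-(benzyloxy)phenyl]chroman-4-one | O=C1CC(c2ccc(OCc3ccccc3)cc2)Oc2cc(OCc3ccccc3)ccc12
F3 | step 2 | rac-{7-(benzyloxy)-2-[4-(benzyloxy)phenyl]-2H-chromen-4-yl}oxy(trimethyl)silane | C[Si](C)(C)OC1=CC(c2ccc(OCc3ccccc3)cc2)Oc2cc(OCc3ccccc3)ccc12
F4 | step 3 | (2E,3E)-1,4-bis(2,4-dihydroxyphenyl)-2,3-bis(4-hydroxybenzylidene)butane-1,4-dione | Oc1ccc(/C=C(/C(=O)c2ccc(O)cc2O)C(=C/c2ccc(O)cc2)\C(=O)c2ccc(O)cc2O)cc1
F5 | step 3 | rac-(2S,3R,2''S,3''R)-7,7''-dihydroxy-2,2''-bis(4-hydroxyphenyl)-3,3''-bichromane-4,4''-dione (C2-symmetric; one enantiomer drawn) | O=C1c2ccc(O)cc2O[C@H](c2ccc(O)cc2)[C@H]1[C@H]1C(=O)c2ccc(O)cc2O[C@@H]1c1ccc(O)cc1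
F0 | step 4 | none | none
A1 | alternative 1 | 1,4-bis[4-(benzyloxy)-2-hydroxyphenyl]butane-1,4-dione | O=C(CCC(=O)c1ccc(OCc2ccccc2)cc1O)c1ccc(OCc2ccccc2)cc1O
A2 | alternative 1 | 4-(benzyloxy)benzaldehyde | O=Cc1ccc(OCc2ccccc2)cc1
A3 | alternative 1 | meso-(2S,3R,2''R,3''S)-7,7''-bis(benzyloxy)-2,2''-bis[4-(benzyloxy)phenyl]-3,3''-bichromane-4,4''-dione (identical with 8) | O=C1c2ccc(OCc3ccccc3)cc2O[C@H](c2ccc(OCc3ccccc3)cc2)[C@H]1[C@@H]1C(=O)c2ccc(OCc3ccccc3)cc2O[C@H]1c1ccc(OCc2ccccc2)cc1
A4 | alternative 2 | (2E,3E)-2,3-bis(4-methoxybenzylidene)succinic acid | COc1ccc(/C=C(/C(=O)O)C(=C/c2ccc(OC)cc2)\C(=O)O)cc1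
A5 | alternative 2 | 3-chloro-5-methoxy-2-(trimethylsilyl)phenyl trifluoromethanesulfonate | COc1cc(Cl)c([Si](C)(C)C)c(OS(=O)(=O)C(F)(F)F)c1
A6 | alternative 2 | meso-(2S,3R,2''R,3''S)-5,5''-dichloro-7,7''-dimethoxy-2,2''-bis(4-methoxyphenyl)-3,3''-bichromane-4,4''-dione | O=C1c2c(Cl)cc(OC)cc2O[C@H](c2ccc(OC)cc2)[C@H]1[C@@H]1C(=O)c2c(Cl)cc(OC)cc2O[C@H]1c1ccc(OC)cc1
A7 | alternative 3 | (1E,3E)-1,4-bis(4-methoxyphenyl)buta-1,3-diene | COc1ccc(/C=C/C=C/c2ccc(OC)cc2)cc1
A8 | alternative 3 | (Z)-1,4-bis(2-fluoro-4-methoxyphenyl)but-2-ene-1,4-dione | COc1ccc(C(=O)/C=C\C(=O)c2ccc(OC)cc2F)c(F)c1
A9 | alternative 3 | all-cis-4,5-bis(2-fluoro-4-methoxybenzoyl)-3,6-bis(4-methoxyphenyl)cyclohexene (meso) | C1=C[C@H](c2ccc(OC)cc2)[C@H](C(=O)c2ccc(OC)cc2F)[C@H](C(=O)c2ccc(OC)cc2F)[C@@H]1c1ccc(OC)cc1
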